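The butenolide (O1′, C2′, C3′, C4′, C5′) is formed by joining its carbonyl carbon C2′ to the vinylic carbon C3′. The precursor is a (Z)-vinyl iodide whose C15/C5′ diol is tied up as a cyclic carbonate: iodine–lithium exchange sends C3′ onto the carbonate carbon, which becomes C2′, and the carbonate ring opens to release 15-OH. The step exploits the cis placing of C3′ and C5′–O across C3′=C4′ and the vicinal oxygens on C15 and C5′. C1–C5 of D-gluconolactone become C13, C14, C15, C5′ and C4′ with all three carbinol centres; larixol supplies the decalin, its C18 hydroxyl entering by 6α-OH-directed C–H silylation.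

Key step: step 19

Remarks:
- Numbering: labdane numbering for the decalin (C17 = methyl on C8, C18 = CH2OH on C4, C19 = methyl on C4, C20 = methyl on C10); side chain C11, C12, C13 (bearing exocyclic C16), C14, C15; butenolide O1′, C2′ (C=O), C3′ (=CH), C4′ (C–CH3), C5′ (CH–O).
- Assumption: larixol is taken as the commercial (13S) natural product. Compounds 4–10 are carried as C13 ketal anomers (centre destroyed in step 8), so C13 is left undefined in their SMILES.

**Route**

Step 1
Reactants: 1 (+)-larixol (labda-8(17),14-diene-6α,13-diol)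
Product: 2 8α,17-epoxylabd-14-ene-6α,13-diol
Conditions: mCPBA (1.05 equiv), NaHCO3, CH2Cl2, −10 → 0 °C
Reagents that add atoms: mCPBA, OOC(=O)c1cccc(Cl)c1
Why: Prilezhaev epoxidation: the electron-richer 1,1-disubstituted exocyclic C8=C17 should react before the monosubstituted vinyl group, and attack from the α face (away from the axial C20 methyl, same side as the 6α-OH) places the epoxide oxygen 8α.

Step 2
Reactants: 2 8α,17-epoxylabd-14-ene-6α,13-diol
Product: 3 labd-14-ene-6α,8α,13-triol
Conditions: LiAlH4, THF, 0 °C → reflux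
Reagents that add atoms: none
Why: SN2 hydride opening of the spiro-epoxide at its CH2 terminus turns C17 into the 8β-methyl and leaves the tertiary 8α-alcohol, so C8 keeps the configuration set in step 1.

Step 3
Reactants: 3 labd-14-ene-6α,8α,13-triol
Product: 5 methyl ketal 8α,13-epoxy-13-methoxy-14,15-dinorlabdan-6α-ol, via hemiketal 4 (not isolated)
Conditions: OsO4 (2 mol%), NaIO4 (4 equiv), 2,6-lutidine, dioxane/H2O, rt; then crude in MeOH, PPTS (cat.), rt
Reagents that add atoms: methanol, CO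
Why: Lemieux–Johnson cleavage: dihydroxylation of the vinyl group and twofold periodate cleavage of the resulting 13,14,15-triol should leave the C13 methyl ketone, which the 8α-OH captures as the trans-fused six-membered hemiketal; acid-catalysed ketalisation with methanol then masks ketone and 8-OH together, so that 6α-OH is the only free hydroxyl.

Step 4
Reactants: 5 methyl ketal 8α,13-epoxy-13-methoxy-14,15-dinorlabdan-6α-ol
Product: 7 oxasilinane (6α-O–SiEt2–C18 bridged ketal), via hydridosilyl ether 6 (not isolated)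
Conditions: Et2SiH2 (1.5 equiv), [Ir(cod)OMe]2 (0.5 mol%), THF, rt, then evaporation; [Rh(cod)Cl]2 (2 mol%), Xantphos (5 mol%), norbornene (1.5 equiv), THF, 100 °C
Reagents that add atoms: diethylsilane, CC[SiH2]CC
Why: Iridium-catalysed dehydrogenative O-silylation followed by rhodium/Xantphos-catalysed hydrosilyl-ether-directed δ-C–H silylation (1,4-diol method): the equatorial 6α-oxygen and the equatorial 4α-methyl C18 are peri (syn-pentane), so the oxasilinane closes as a third chair; the γ positions C4, C8 and C10 carry no hydrogen, and the choice of the α-methyl over the axial C19 sets the C4 stereocentre.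

Step 5
Reactants: 7 oxasilinane
Product: 8 8α,13-epoxy-13-methoxy-14,15-dinorlabdane-6α,18-diol
Conditions: H2O2 (30% aq.), KHCO3, KF, THF/MeOH, 50 °C
Reagents that add atoms: hydrogen peroxide, OO
Why: Tamao–Fleming oxidation converts the C18–Si bond into C18–OH and frees 6α-OH, the basic medium leaving the ketal intact.

Step 6
Reactants: 8 8α,13-epoxy-13-methoxy-14,15-dinorlabdane-6α,18-diol
Product: 9 6α,18-bis(tert-butyldimethylsilyloxy)-8α,13-epoxy-13-methoxy-14,15-dinorlabdane
Conditions: TBSOTf (3 equiv), 2,6-lutidine, CH2Cl2, −78 → 0 °C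
Reagents that add atoms: tert-butyldimethylsilyl triflate, CC(C)(C)[Si](C)(C)OS(=O)(=O)C(F)(F)F
Why: O-silylation with the silyl triflate (needed for the hindered 6α-OH) protects the 1,4-diol for the radical, organometallic and basic steps ahead.

Step 7
Reactants: 9 bis-silyl methyl ketal
Product: 10 hemiketal 6α,18-bis(tert-butyldimethylsilyloxy)-8α,13-epoxy-14,15-dinorlabdan-13-ol
Conditions: PPTS (0.2 equiv), acetone/H2O (10:1), rt
Reagents that add atoms: water, O
Why: Mild acid-catalysed hydrolysis of the mixed methyl ketal regenerates the hemiketal hydroxyl while the silyl ethers should survive PPTS.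

Step 8
Reactants: 10 bis-silyl hemiketal
Product: 11 8α-acetoxy-12-iodo-6α,18-bis(tert-butyldimethylsilyloxy)-13,14,15,16-tetranorlabdane
Conditions: PhI(OAc)2 (1.5 equiv), I2 (1 equiv), cyclohexane, visible light, rt
Reagents that add atoms: iodine, II
Why: Suárez hypoiodite reaction: the anomeric alkoxy radical on C13–O undergoes β-scission of the ring bond C12–C13, the primary C12 radical is trapped by iodine and C13/C16 end up as the acetyl group of the 8α-acetate, so truncation of the side chain and protection of the tertiary alcohol occur in one operation.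

Step 9
Reactants: 12 D-glucono-1,5-lactone
Product: 13 methyl 3,4:5,6-di-O-isopropylidene-D-gluconate
Conditions: 2,2-dimethoxypropane, acetone, MeOH, p-TsOH (cat.), rt
Reagents that add atoms: 2,2-dimethoxypropane, COC(C)(C)OC; methanol, CO
Why: Acid-catalysed methanolysis of the lactone and acetonation of the acyclic gluconate should give the 3,4:5,6-diacetonide with free 2-OH; C2, C3 and C4 (the future C14, C15 and C5′) are untouched.

Step 10
Reactants: 13 methyl 3,4:5,6-di-O-isopropylidene-D-gluconate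
Product: 14 methyl 2-O-tert-butyldimethylsilyl-3,4:5,6-di-O-isopropylidene-D-gluconate
Conditions: TBSOTf, 2,6-lutidine, CH2Cl2, 0 °C
Reagents that add atoms: tert-butyldimethylsilyl triflate, CC(C)(C)[Si](C)(C)OS(=O)(=O)C(F)(F)F
Why: Standard O-silylation of the α-hydroxy ester protects the future 14-OH.

Step 11
Reactants: 14 silylated gluconate ester
Product: 15 S-ethyl 2-O-tert-butyldimethylsilyl-3,4:5,6-di-O-isopropylidene-D-thiogluconate
Conditions: AlMe3, EtSH, CH2Cl2, 0 °C → rt
Reagents that add atoms: ethanethiol, CCS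
Why: Aluminium thiolate transesterification (Me2AlSEt) converts the methyl ester directly into the thioester needed for ketone synthesis without touching the acetonides or the α-silyloxy centre.

Step 12
Reactants: 11 acetoxy iodide; 15 thioester
Product: 17 ketone (C13=O between C12 and C14; 8α-acetate, 6,18,14-tris-TBS, 15,5′- and terminal acetonides), via alkylzinc iodide 16 (not isolated)
Conditions: Zn dust (activated), LiCl, THF, 40 °C; then 15, PdCl2(PPh3)2 (10 mol%), toluene/THF, rt
Reagents that add atoms: none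
Why: Fukuyama coupling: zinc insertion into the primary C12–I bond and palladium-catalysed acylation by the thioester form the C12–C13 bond under neutral conditions that spare the acetate, silyl ethers and acetonides and should not epimerise C14.

Step 13
Reactants: 17 ketone
Product: 18 13(16)-methylene compound
Conditions: Ph3PCH3Br, KOtBu, THF, 0 °C → rt
Reagents that add atoms: methyltriphenylphosphonium bromide, C[P+](c1ccccc1)(c1ccccc1)c1ccccc1.[Br-]
Why: Wittig methylenation installs the exocyclic C16 on C13; the unstabilised ylide should react with the ketone much faster than with the hindered tertiary acetate.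

Step 14
Reactants: 18 13(16)-methylene compound
Product: 19 C4′ aldehyde (terminal acetonide cleaved, 15,5′-acetonide kept)
Conditions: H5IO6 (2 equiv), EtOAc, rt
Reagents that add atoms: none
Why: Periodic acid hydrolyses the terminal (monosubstituted) dioxolane selectively and cleaves the liberated 1,2-diol in the same pot (glycol cleavage), leaving the internal trans-acetonide and giving the C4′ aldehyde.

Step 15
Reactants: 19 C4′ aldehyde
Product: 20 terminal alkyne (C4′≡C3′H)
Conditions: dimethyl (1-diazo-2-oxopropyl)phosphonate, K2CO3, MeOH, 0 °C → rt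
Reagents that add atoms: Ohira–Bestmann reagent, COP(=O)(OC)C(=[N+]=[N-])C(C)=O
Why: Seyferth–Gilbert homologation (Ohira–Bestmann variant) adds C3′ as the alkyne terminus under mild carbonate conditions; C5′ sits in the more stable trans-dioxolane, so epimerisation is not expected.

Step 16
Reactants: 20 terminal alkyne
Product: 21 alkyne 15,5′-diol
Conditions: Me2BBr (4 equiv), CH2Cl2, −78 °C; then aq. NaHCO3
Reagents that add atoms: none
Why: Lewis-acid cleavage of the isopropylidene acetal at −78 °C frees the 15,5′-diol under aprotic conditions that the silyl ethers and the tertiary acetate should tolerate.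

Step 17
Reactants: 21 alkyne 15,5′-diol
Product: 23 (Z)-vinyl iodide 8,15,5′-triol, via vinylmagnesium chelate 22 (not isolated)
Conditions: MeMgBr (8 equiv), CuI (20 mol%), THF/toluene, −20 °C → rt; then I2, THF, −78 → 0 °C; aq. Na2S2O3
Reagents that add atoms: methylmagnesium bromide, C[Mg]Br; iodine, II
Why: Alkoxide-directed copper-catalysed anti-carbomagnesiation of the propargylic alcohol delivers methyl to C4′ and magnesium to C3′ in a five-membered chelate; iodinolysis with retention gives the (Z)-iodide, and the excess Grignard reagent also removes the 8-O-acetyl group.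

Step 18
Reactants: 23 (Z)-vinyl iodide triol
Product: 24 15,5′-cyclic carbonate
Conditions: 1,1′-carbonyldiimidazole (1.5 equiv), DMAP (cat.), CH2Cl2, rt
Reagents that add atoms: 1,1′-carbonyldiimidazole, O=C(n1ccnc1)n1ccnc1
Why: Carbonyl transfer from CDI to the syn-1,2-diol closes the trans-disubstituted five-membered carbonate; the tertiary 8-OH is too hindered to be acylated and O14, O6 and O18 are silylated.

Step 19
Reactants: 24 15,5′-cyclic carbonate
Product: 27 6,18,14-tris-O-TBS butenolide (15-OH and 8-OH free), via vinyllithium 25 (not isolated), via bicyclic alkoxide 26 (not isolated)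
Conditions: t-BuLi (3.2 equiv), THF/Et2O, −100 °C, then −78 → −40 °C; AcOH/THF quench at −78 °C
Reagents that add atoms: none
Why: Iodine–lithium exchange (one further equivalent of t-BuLi serves the 8-OH) is faster than addition of t-BuLi to the carbonate and gives the configurationally stable (Z)-vinyllithium 25, whose carbanion C3′ is held by the C3′=C4′ geometry above the carbonate carbonyl carbon. Attack of C3′ on that carbon (5-exo-trig with respect to the C=O; the butenolide ring O1′–C2′–C3′–C4′–C5′ is closed by the new C2′–C3′ bond) gives the 2,7-dioxabicyclo[2.2.1]heptene alkoxide 26, which opens by loss of the O15 alkoxide to the conjugated γ-lactone. The closest known reactions are Parham cycloacylations, in which aryl- and vinyllithiums made by halogen–lithium exchange are acylated by internal carbamates, carbonates and esters. No stereocentre is created: C5′ and C15 come unchanged from D-gluconate, and the only transient centre, C2′ in 26, is lost on ring opening. The step needs cyclisation before protonation or intermolecular attack, which the Z geometry from step 17 and the low temperature should secure; it also needs collapse of 26 to the five-membered rather than the six-membered lactone, which equilibration through 26 (butenolide more stable than the 5,6-dihydropyran-2-one) and the cold acidic quench should secure.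

Step 20
Reactants: 27 tris-O-TBS butenolide
Product: 28 CNP0301623.1 (target)
Conditions: aq. HF (48%), MeCN, 0 °C → rt
Reagents that add atoms: none
Why: Fluoride-mediated global desilylation under mildly acidic conditions that the butenolide, the allylic alcohol and the tertiary alcohol should tolerate.

**Compound list**

1 | (+)-larixol, labda-8(17),14-diene-6α,13-diol | C=C[C@@](C)(O)CC[C@@H]1[C@@]2(C)CCCC(C)(C)[C@@H]2[C@@H](O)CC1=C | starting material
2 | 8α,17-epoxylabd-14-ene-6α,13-diol | C=C[C@@](C)(O)CC[C@@H]1[C@@]2(C)CCCC(C)(C)[C@@H]2[C@@H](O)C[C@@]1(C3)O3 | intermediate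
3 | labd-14-ene-6α,8α,13-triol | C=C[C@@](C)(O)CC[C@@H]1[C@@]2(C)CCCC(C)(C)[C@@H]2[C@@H](O)C[C@@]1(C)O | intermediate
4 | hemiketal 8α,13-epoxy-14,15-dinorlabdane-6α,13-diol (C13 anomers) | CC1(O)CC[C@@H]2[C@@]3(C)CCCC(C)(C)[C@@H]3[C@@H](O)C[C@@]2(C)O1 | intermediate
5 | methyl ketal 8α,13-epoxy-13-methoxy-14,15-dinorlabdan-6α-ol | COC1(C)CC[C@@H]2[C@@]3(C)CCCC(C)(C)[C@@H]3[C@@H](O)C[C@@]2(C)O1 | intermediate
6 | 6α-O-diethyl(hydrido)silyl ether of 5 | COC1(C)CC[C@@H]2[C@@]3(C)CCCC(C)(C)[C@@H]3[C@@H](O[SiH](CC)CC)C[C@@]2(C)O1 | intermediate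
7 | oxasilinane, 6α-O–Si(Et)2–C18 bridged ketal | COC1(C)CC[C@@H]2[C@@]3(C)CCC[C@@](C)(C[Si](CC)(CC)O4)[C@@H]3[C@@H]4C[C@@]2(C)O1 | intermediate
8 | 8α,13-epoxy-13-methoxy-14,15-dinorlabdane-6α,18-diol | COC1(C)CC[C@@H]2[C@@]3(C)CCC[C@@](C)(CO)[C@@H]3[C@@H](O)C[C@@]2(C)O1 | intermediate
9 | 6α,18-bis-TBS ether of 8 | COC1(C)CC[C@@H]2[C@@]3(C)CCC[C@@](C)(CO[Si](C)(C)C(C)(C)C)[C@@H]3[C@@H](O[Si](C)(C)C(C)(C)C)C[C@@]2(C)O1 | intermediate
10 | hemiketal 6α,18-bis(TBS-oxy)-8α,13-epoxy-14,15-dinorlabdan-13-ol | CC1(O)CC[C@@H]2[C@@]3(C)CCC[C@@](C)(CO[Si](C)(C)C(C)(C)C)[C@@H]3[C@@H](O[Si](C)(C)C(C)(C)C)C[C@@]2(C)O1 | intermediate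
11 | 8α-acetoxy-12-iodo-6α,18-bis(TBS-oxy)-13,14,15,16-tetranorlabdane | ICC[C@@H]1[C@@]2(C)CCC[C@@](C)(CO[Si](C)(C)C(C)(C)C)[C@@H]2[C@@H](O[Si](C)(C)C(C)(C)C)C[C@@]1(C)OC(C)=O | intermediate
12 | D-glucono-1,5-lactone | OC[C@H]1OC(=O)[C@H](O)[C@@H](O)[C@@H]1O | starting material
13 | methyl 3,4:5,6-di-O-isopropylidene-D-gluconate | COC(=O)[C@H](O)[C@H]1OC(C)(C)O[C@@H]1[C@H]1COC(C)(C)O1 | intermediate
14 | methyl 2-O-TBS-3,4:5,6-di-O-isopropylidene-D-gluconate | COC(=O)[C@H](O[Si](C)(C)C(C)(C)C)[C@H]1OC(C)(C)O[C@@H]1[C@H]1COC(C)(C)O1 | intermediate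
15 | S-ethyl 2-O-TBS-3,4:5,6-di-O-isopropylidene-D-thiogluconate | CCSC(=O)[C@H](O[Si](C)(C)C(C)(C)C)[C@H]1OC(C)(C)O[C@@H]1[C@H]1COC(C)(C)O1 | intermediate
16 | alkylzinc iodide from 11 | I[Zn]CC[C@@H]1[C@@]2(C)CCC[C@@](C)(CO[Si](C)(C)C(C)(C)C)[C@@H]2[C@@H](O[Si](C)(C)C(C)(C)C)C[C@@]1(C)OC(C)=O | intermediate
17 | C13 ketone (8α-OAc, 6,18,14-tris-TBS, two acetonides) | O=C(CC[C@@H]1[C@@]2(C)CCC[C@@](C)(CO[Si](C)(C)C(C)(C)C)[C@@H]2[C@@H](O[Si](C)(C)C(C)(C)C)C[C@@]1(C)OC(C)=O)[C@H](O[Si](C)(C)C(C)(C)C)[C@H]1OC(C)(C)O[C@@H]1[C@H]1COC(C)(C)O1 | intermediate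
18 | 13(16)-methylene compound | C=C(CC[C@@H]1[C@@]2(C)CCC[C@@](C)(CO[Si](C)(C)C(C)(C)C)[C@@H]2[C@@H](O[Si](C)(C)C(C)(C)C)C[C@@]1(C)OC(C)=O)[C@H](O[Si](C)(C)C(C)(C)C)[C@H]1OC(C)(C)O[C@@H]1[C@H]1COC(C)(C)O1 | intermediate
19 | C4′ aldehyde | C=C(CC[C@@H]1[C@@]2(C)CCC[C@@](C)(CO[Si](C)(C)C(C)(C)C)[C@@H]2[C@@H](O[Si](C)(C)C(C)(C)C)C[C@@]1(C)OC(C)=O)[C@H](O[Si](C)(C)C(C)(C)C)[C@H]1OC(C)(C)O[C@@H]1C=O | intermediate
20 | terminal alkyne, 15,5′-acetonide | C=C(CC[C@@H]1[C@@]2(C)CCC[C@@](C)(CO[Si](C)(C)C(C)(C)C)[C@@H]2[C@@H](O[Si](C)(C)C(C)(C)C)C[C@@]1(C)OC(C)=O)[C@H](O[Si](C)(C)C(C)(C)C)[C@H]1OC(C)(C)O[C@@H]1C#C | intermediate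
21 | alkyne 15,5′-diol | C=C(CC[C@@H]1[C@@]2(C)CCC[C@@](C)(CO[Si](C)(C)C(C)(C)C)[C@@H]2[C@@H](O[Si](C)(C)C(C)(C)C)C[C@@]1(C)OC(C)=O)[C@H](O[Si](C)(C)C(C)(C)C)[C@@H](O)[C@H](O)C#C | intermediate
22 | vinylmagnesium chelate (O5′–Mg–C3′ ring, 8-O and 15-O magnesium alkoxides) | C=C(CC[C@@H]1[C@@]2(C)CCC[C@@](C)(CO[Si](C)(C)C(C)(C)C)[C@@H]2[C@@H](O[Si](C)(C)C(C)(C)C)C[C@@]1(C)O[Mg]Br)[C@H](O[Si](C)(C)C(C)(C)C)[C@@H](O[Mg]Br)[C@@H]1O[Mg]C=C1C | intermediate
23 | (Z)-vinyl iodide 8,15,5′-triol | C=C(CC[C@@H]1[C@@]2(C)CCC[C@@](C)(CO[Si](C)(C)C(C)(C)C)[C@@H]2[C@@H](O[Si](C)(C)C(C)(C)C)C[C@@]1(C)O)[C@H](O[Si](C)(C)C(C)(C)C)[C@@H](O)[C@H](O)/C(C)=C\I | intermediate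
24 | 15,5′-cyclic carbonate of 23 | C=C(CC[C@@H]1[C@@]2(C)CCC[C@@](C)(CO[Si](C)(C)C(C)(C)C)[C@@H]2[C@@H](O[Si](C)(C)C(C)(C)C)C[C@@]1(C)O)[C@H](O[Si](C)(C)C(C)(C)C)[C@H]1OC(=O)O[C@@H]1/C(C)=C\I | intermediate
25 | (Z)-vinyllithium (8-O-lithium alkoxide) | C=C(CC[C@@H]1[C@@]2(C)CCC[C@@](C)(CO[Si](C)(C)C(C)(C)C)[C@@H]2[C@@H](O[Si](C)(C)C(C)(C)C)C[C@@]1(C)O[Li])[C@H](O[Si](C)(C)C(C)(C)C)[C@H]1OC(=O)O[C@@H]1/C(C)=C\[Li] | intermediate
26 | bicyclic alkoxide, 2,7-dioxabicyclo[2.2.1]hept-5-ene tetrahedral intermediate | C=C(CC[C@@H]1[C@@]2(C)CCC[C@@](C)(CO[Si](C)(C)C(C)(C)C)[C@@H]2[C@@H](O[Si](C)(C)C(C)(C)C)C[C@@]1(C)O[Li])[C@H](O[Si](C)(C)C(C)(C)C)[C@H]1O[C@]2(O[Li])C=C(C)[C@H]1O2 | intermediate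
27 | 6,18,14-tris-O-TBS butenolide | C=C(CC[C@@H]1[C@@]2(C)CCC[C@@](C)(CO[Si](C)(C)C(C)(C)C)[C@@H]2[C@@H](O[Si](C)(C)C(C)(C)C)C[C@@]1(C)O)[C@H](O[Si](C)(C)C(C)(C)C)[C@@H](O)[C@@H]1OC(=O)C=C1C | intermediate
28 | CNP0301623.1 | C=C(CC[C@@H]1[C@@]2(C)CCC[C@@](C)(CO)[C@@H]2[C@@H](O)C[C@@]1(C)O)[C@H](O)[C@@H](O)[C@@H]1OC(=O)C=C1C | target

**Totals and risks**

Total step count: 20. Longest linear sequence: 17 steps (steps 1–8 and 12–20 from larixol); the gluconate branch (steps 9–11) joins at step 12.

Steps most likely to fail: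

1. Step 19 (key step). The vinyllithium may be protonated or attacked intermolecularly before it cyclises. The tetrahedral intermediate may collapse towards the six-membered lactone. The product alkoxide may epimerise C5′ through the furanolate. Fallback: set out from the (Z)-vinyl iodide triol 23 and run a palladium-catalysed carbonylative lactonisation (Pd(PPh3)4, CO 1 atm, Et3N, MeCN/THF, 50 °C). The C2′–C3′ bond is then formed at palladium by CO insertion and the 5′-oxygen completes the five-membered lactone, which gives 27 directly. This fallback makes no new compound F0 and comes back to the route at 27.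

2. Step 4. C–H activation at the hindered peri methyl may not occur, or silylation may go to another δ position. Fallback: set out from methyl ketal 5 and use the hypoiodite reaction (PhI(OAc)2, I2, hν). A 1,5-hydrogen transfer from C18 to the 6α-alkoxy radical and ring closure should give the 6α,18-epoxide F1. Buffered RuCl3/NaIO4 oxidation of the ether CH2 gives the 18,6α-olide F2, and LiAlH4 reduction returns to the route at diol 8.

3. Step 12. Zinc insertion may be sluggish, and acyl transfer from the hindered α-silyloxy thioester to palladium may be slow, so that the organozinc is lost by protonation. Fallback: set out from thioester 15 and reduce it with DIBAL-H at −78 °C to the aldehyde F3. Couple F3 with iodide 11 in a cobalt-catalysed alkyl Nozaki–Hiyama–Kishi reaction (CrCl2, cat. vitamin B12, DMF) to the C13 carbinol F4 (both epimers). Dess–Martin oxidation returns to the route at ketone 17.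

Further compounds
F0 | step 19 | none | none
F1 | step 4 | 6α,18-epoxide of methyl ketal 5 | COC1(C)CC[C@@H]2[C@@]3(C)CCC[C@@](C)(CO4)[C@@H]3[C@@H]4C[C@@]2(C)O1
F2 | step 4 | 18,6α-olide of methyl ketal 5 | COC1(C)CC[C@@H]2[C@@]3(C)CCC[C@@](C)(C(=O)O4)[C@@H]3[C@@H]4C[C@@]2(C)O1
F3 | step 12 | 2-O-TBS-3,4:5,6-di-O-isopropylidene-aldehydo-D-glucose | O=C[C@H](O[Si](C)(C)C(C)(C)C)[C@H]1OC(C)(C)O[C@@H]1[C@H]1COC(C)(C)O1
F4 | step 12 | C13 carbinol (C13 epimers) | OC(CC[C@@H]1[C@@]2(C)CCC[C@@](C)(CO[Si](C)(C)C(C)(C)C)[C@@H]2[C@@H](O[Si](C)(C)C(C)(C)C)C[C@@]1(C)OC(C)=O)[C@H](O[Si](C)(C)C(C)(C)C)[C@H]1OC(C)(C)O[C@@H]1[C@H]1COC(C)(C)O1
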